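The α‑methylene γ‑lactone is annulated last onto a finished ten‑membered ring by disconnecting C7–C11 and C11=C13 (germacrane numbering). The step exploits one feature: in the lactone fused at C6–C7 of the ten‑membered ring, the C7–C11 bond is trans to both O6 and O8. A phosphonoacetate carbanion tethered to O6 opens a cis C7/C8 epoxide at C7 from the rear, which closes the lactone, sets C7 and frees the C8 hydroxyl, and formaldehyde then installs the exocyclic methylene in the same flask. The precursor is the 1(10)E,3Z‑dienone ring (closed by metathesis at C7=C8) with a C5 silyl ether, a C6 phosphonoacetate and a cis 7,8‑epoxide on the O6 face.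

Key step: step 15

Remark 1: the descriptors were re‑derived from the target SMILES as 5R,6S,7R,8S, 1(10)E, 3Z and Z in the angelate; the open‑chain C5/C6 diol is therefore anti, and the germacrane locants C1–C13 are used in the text for every intermediate.
Remark 2: (S)‑but‑3‑ene‑1,2‑diol is assumed to be bought as the single enantiomer, and formaldehyde 23 is charged as paraformaldehyde.
Remark 3: O5 carries a tert‑butyldimethylsilyl ether from step 7 to the end and O6 stays silylated until the ring is closed, because a free hydroxyl at either position of the open‑chain Z‑enone would close onto the C2 carbonyl (five‑membered hemiketal and furan from O5, six‑membered hemiketal from O6).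

Step 1
Reactants: 1 pent-1-en-4-yne
Product: 3 (E)-1-iodo-2-methylpenta-1,4-diene, via alkenylalane 2 (not isolated)
Conditions: AlMe3, Cp2ZrCl2 (cat.), CH2Cl2, 0 °C to rt; then I2, THF, −30 to 0 °C
Reagents that add atoms: trimethylaluminium, C[Al](C)C; iodine, II
Why: Zirconium‑catalysed Negishi carboalumination adds methyl and aluminium syn across the terminal alkyne (methyl to the internal carbon, the alkene being left alone) and iodinolysis of the C–Al bond with retention gives the E iodide that becomes C10=C1.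

Step 2
Reactants: 4 but-2-yn-1-ol
Product: 6 (Z)-3-iodobut-2-en-1-ol, via alkenylaluminate 5 (not isolated)
Conditions: NaAlH2(OCH2CH2OMe)2, THF, 0 °C to rt; then I2, −78 to 0 °C
Reagents that add atoms: iodine, II
Why: Alkoxide‑directed trans‑hydroalumination of the propargylic alcohol places aluminium on the distal carbon (C4) in a five‑membered chelate, and iodinolysis with retention gives the Z iodide in which iodine (the site of the future C5) is cis to the CH2O carbon (the future C2).

Step 3
Reactants: 6 (Z)-3-iodobut-2-en-1-ol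
Product: 7 (Z)-triethyl[(3-iodobut-2-en-1-yl)oxy]silane
Conditions: Et3SiCl, imidazole, CH2Cl2, 0 °C
Reagents that add atoms: chlorotriethylsilane, CC[Si](Cl)(CC)CC
Why: Routine silylation of a primary alcohol, the triethylsilyl ether being chosen because a primary one can later be oxidised directly under Swern conditions.

Step 4
Reactants: 8 (S)-but-3-ene-1,2-diol
Product: 9 (S)-3,4-bis(triethylsilyloxy)but-1-ene
Conditions: Et3SiCl, imidazole, DMF, 0 °C to rt
Reagents that add atoms: chlorotriethylsilane, CC[Si](Cl)(CC)CC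
Why: Routine bis‑silylation that leaves the chiral‑pool stereocentre (the future C6) untouched and gives a non‑chelating α‑oxygen substituent for the later addition.

Step 5
Reactants: 9 (S)-3,4-bis(triethylsilyloxy)but-1-ene
Product: 10 (S)-2-(triethylsilyloxy)but-3-enal
Conditions: (COCl)2, DMSO, CH2Cl2, −78 to −30 °C; then i-Pr2NEt, −78 to 0 °C; used crude
Reagents that add atoms: none
Why: Under Swern conditions a primary triethylsilyl ether is cleaved and oxidised in the same flask while the secondary one survives, and the low temperature and hindered base should keep the α‑stereocentre and the unconjugated vinyl group intact.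

Step 6
Reactants: 7 (Z)-triethyl[(3-iodobut-2-en-1-yl)oxy]silane, 10 (S)-2-(triethylsilyloxy)but-3-enal
Product: 12 (2Z,4R,5S)-3-methyl-1,5-bis(triethylsilyloxy)hepta-2,6-dien-4-ol, via alkenyllithium 11 (not isolated)
Conditions: 7, t-BuLi (2 equiv), Et2O, −78 °C; then 10, −78 °C, cold quench
Reagents that add atoms: none
Why: Iodine–lithium exchange keeps the alkene geometry and Felkin–Anh 1,2‑addition to the α‑silyloxy aldehyde (nucleophile anti to the non‑chelating C–OSi bond) should favour the anti carbinol, which sets C5 as R relative to the S centre C6, the minor syn epimer being removed by chromatography.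

Step 7
Reactants: 12 (2Z,4R,5S)-3-methyl-1,5-bis(triethylsilyloxy)hepta-2,6-dien-4-ol
Product: 13 (2Z,4R,5S)-4-(tert-butyldimethylsilyloxy)-3-methyl-1,5-bis(triethylsilyloxy)hepta-2,6-diene
Conditions: TBSOTf, 2,6-lutidine, CH2Cl2, −78 to 0 °C
Reagents that add atoms: tert-butyldimethylsilyl triflate, CC(C)(C)[Si](C)(C)OS(=O)(=O)C(F)(F)F
Why: Silyl triflate silylation caps the hindered secondary C5 hydroxyl with the group that stays to the last step and that blocks hemiketal and furan formation with the later C2 ketone.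

Step 8
Reactants: 13 (2Z,4R,5S)-4-(tert-butyldimethylsilyloxy)-3-methyl-1,5-bis(triethylsilyloxy)hepta-2,6-diene
Product: 14 (2Z,4R,5S)-4-(tert-butyldimethylsilyloxy)-3-methyl-5-(triethylsilyloxy)hepta-2,6-dienal
Conditions: (COCl)2, DMSO, CH2Cl2, −78 to −30 °C; then i-Pr2NEt, −78 to 0 °C
Reagents that add atoms: none
Why: The Swern reagent cleaves only the primary allylic triethylsilyl ether and oxidises it in the same flask to the Z enal (C2), the two secondary silyl ethers being inert and the hindered base limiting Z‑to‑E isomerisation.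

Step 9
Reactants: 3 (E)-1-iodo-2-methylpenta-1,4-diene, 14 (2Z,4R,5S)-4-(tert-butyldimethylsilyloxy)-3-methyl-5-(triethylsilyloxy)hepta-2,6-dienal
Product: 16 (4E,7Z,9R,10S)-9-(tert-butyldimethylsilyloxy)-4,8-dimethyl-10-(triethylsilyloxy)dodeca-1,4,7,11-tetraen-6-ol (both carbinol epimers), via dienyllithium 15 (not isolated)
Conditions: 3, t-BuLi (2 equiv), Et2O, −78 °C; then 14, −78 °C
Reagents that add atoms: none
Why: Iodine–lithium exchange with retention of the E geometry and 1,2‑addition of the alkenyllithium to the enal form C1–C2, and the new carbinol centre needs no control because it is oxidised in the next step.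

Step 10
Reactants: 16 (4E,7Z,9R,10S)-9-(tert-butyldimethylsilyloxy)-4,8-dimethyl-10-(triethylsilyloxy)dodeca-1,4,7,11-tetraen-6-ol
Product: 17 (4E,7Z,9R,10S)-9-(tert-butyldimethylsilyloxy)-4,8-dimethyl-10-(triethylsilyloxy)dodeca-1,4,7,11-tetraen-6-one
Conditions: Dess–Martin periodinane, pyridine, CH2Cl2, 0 °C
Reagents that add atoms: none
Why: Buffered Dess–Martin oxidation of the bis‑allylic alcohol gives the cross‑conjugated dienone without touching the silyl ethers or the Z enone geometry.

Step 11
Reactants: 17 (4E,7Z,9R,10S)-9-(tert-butyldimethylsilyloxy)-4,8-dimethyl-10-(triethylsilyloxy)dodeca-1,4,7,11-tetraen-6-one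
Product: 18 (1(10)E,3Z,7Z,5R,6S)-5-(tert-butyldimethylsilyloxy)-6-(triethylsilyloxy)-11,12,13-trinorgermacra-1(10),3,7-trien-2-one
Conditions: second-generation Grubbs catalyst RuCl2(=CHPh)(H2IMes)(PCy3) (10 mol %), 1,4-benzoquinone, toluene, 80 °C, 1 mM
Reagents that add atoms: none
Why: In this ring‑closing olefin metathesis the catalyst should load at the unhindered C8 allyl terminus and close onto the C7 vinyl group with loss of ethylene, the new disubstituted olefin being necessarily Z in a ten‑membered ring that already holds an E and a Z double bond, while the E geometry of C10=C1 rules out six‑ring closure onto C3=C4.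

Step 12
Reactants: 18 (1(10)E,3Z,7Z,5R,6S)-5-(tert-butyldimethylsilyloxy)-6-(triethylsilyloxy)-11,12,13-trinorgermacra-1(10),3,7-trien-2-one
Product: 19 (1(10)E,3Z,7Z,5R,6S)-5-(tert-butyldimethylsilyloxy)-6-hydroxy-11,12,13-trinorgermacra-1(10),3,7-trien-2-one
Conditions: HF·pyridine, pyridine, THF, 0 °C
Reagents that add atoms: none
Why: Selective desilylation works because buffered HF·pyridine cleaves a secondary triethylsilyl ether much faster than the neighbouring tert‑butyldimethylsilyl ether, and in the ring the freed C6 hydroxyl cannot close onto C2 without forcing the E olefin into an eight‑membered ring.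

Step 13
Reactants: 19 (1(10)E,3Z,7Z,5R,6S)-5-(tert-butyldimethylsilyloxy)-6-hydroxy-11,12,13-trinorgermacra-1(10),3,7-trien-2-one
Product: 20 (1(10)E,3Z,5R,6S,7R,8S)-5-(tert-butyldimethylsilyloxy)-7,8-epoxy-6-hydroxy-11,12,13-trinorgermacra-1(10),3-dien-2-one (cis epoxide on the face of the C6 hydroxyl)
Conditions: VO(acac)2 (cat.), t-BuOOH, CH2Cl2, 0 °C to rt
Reagents that add atoms: tert-butyl hydroperoxide, CC(C)(C)OO
Why: In this vanadium‑catalysed hydroxyl‑directed epoxidation the C6 vanadate ester delivers the peroxide oxygen to the C7=C8 face on its own side, the course followed by medium‑ring (Z)‑cycloalk‑2‑en‑1‑ols, which sets C7 and C8 together as the cis epoxide syn to O6 while the electron‑poor dienone olefins are not attacked.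

Step 14
Reactants: 20 (1(10)E,3Z,5R,6S,7R,8S)-5-(tert-butyldimethylsilyloxy)-7,8-epoxy-6-hydroxy-11,12,13-trinorgermacra-1(10),3-dien-2-one, 21 diethylphosphonoacetic acid
Product: 22 (1(10)E,3Z,5R,6S,7S,8S)-5-(tert-butyldimethylsilyloxy)-6-[2-(diethoxyphosphoryl)acetoxy]-7,8-epoxy-11,12,13-trinorgermacra-1(10),3-dien-2-one
Conditions: 21, DCC, DMAP (cat.), CH2Cl2, 0 °C to rt
Reagents that add atoms: none
Why: Steglich esterification acylates the hindered secondary epoxy alcohol under neutral carbodiimide conditions that leave the epoxide, the silyl ether and the dienone untouched.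

Step 15
Reactants: 22 (1(10)E,3Z,5R,6S,7S,8S)-5-(tert-butyldimethylsilyloxy)-6-[2-(diethoxyphosphoryl)acetoxy]-7,8-epoxy-11,12,13-trinorgermacra-1(10),3-dien-2-one, 23 formaldehyde
Product: 26 (1(10)E,3Z,5R,6S,7R,8S)-5-(tert-butyldimethylsilyloxy)-8-hydroxy-2-oxogermacra-1(10),3,11(13)-trien-12,6-olide, via sodium phosphonoacetate enolate 24 (not isolated), via α-phosphono lactone anion 25 (not isolated)
Conditions: NaH (1.0 equiv), THF, 0 °C to rt; then (CH2O)n, 0 °C to rt
Reagents that add atoms: none
Why: One equivalent of NaH deprotonates only the phosphonoacetate methylene, whose carbanion carbon C11 attacks C7 from the side opposite the epoxide oxygen and leaves that oxygen on C8; the C8 alkoxide is then protonated by the more acidic C11–H, and the resulting α‑phosphono lactone anion undergoes Horner–Wadsworth–Emmons olefination with formaldehyde to give C11=C13 and sodium diethyl phosphate. The closest known reactions are the intramolecular opening of epoxides by ester‑stabilised carbanions and the telescoped cyclisation/Horner–Wadsworth–Emmons methylenation of tethered phosphonoacetates. The γ‑lactone closes in the 5‑exo‑tet mode. C7 is set by SN2 inversion and is therefore dictated by the epoxide configuration fixed in step 13, while C8 keeps its oxygen with retention, so that the C7–C11 bond ends trans to both O6 and O8. The step needs attack at C7 (5‑exo) and not at C8 (6‑endo), which the three‑atom O6–C12–C11 tether secures because it can line up only with the rear of the C7–O bond when the C5–C6–C7–C8 backbone is extended and O6 lies anti to the epoxide oxygen, whereas addition to C4 of the dienone would need a bridged lactone with a quaternary carbon and is reversible. Phosphoryl transfer to O8, lactone migration to O8 and deprotonation of the dienone are held back by the exact base stoichiometry, the fast internal proton transfer, the low temperature and the addition of formaldehyde as soon as the epoxide is consumed.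

Step 16
Reactants: 26 (1(10)E,3Z,5R,6S,7R,8S)-5-(tert-butyldimethylsilyloxy)-8-hydroxy-2-oxogermacra-1(10),3,11(13)-trien-12,6-olide, 27 angelic acid
Product: 29 (1(10)E,3Z,5R,6S,7R,8S)-8-angeloyloxy-5-(tert-butyldimethylsilyloxy)-2-oxogermacra-1(10),3,11(13)-trien-12,6-olide, via mixed anhydride 28 (not isolated)
Conditions: 27, 2,4,6-Cl3C6H2COCl, Et3N, toluene, rt; then 26, toluene, 75 °C
Reagents that add atoms: none
Why: Yamaguchi esterification through the preformed mixed anhydride, run without a nucleophilic pyridine catalyst, acylates the only free hydroxyl (C8) without isomerising the angelate to the tiglate or adding to the α‑methylene lactone.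

Step 17
Reactants: 29 (1(10)E,3Z,5R,6S,7R,8S)-8-angeloyloxy-5-(tert-butyldimethylsilyloxy)-2-oxogermacra-1(10),3,11(13)-trien-12,6-olide
Product: 30 (1(10)E,3Z,5R,6S,7R,8S)-8-angeloyloxy-5-hydroxy-2-oxogermacra-1(10),3,11(13)-trien-12,6-olide
Conditions: HF·pyridine, THF, 0 °C to rt
Reagents that add atoms: none
Why: Fluoride‑mediated desilylation under mildly acidic conditions removes the C5 silyl ether while the α‑methylene lactone, the angelate and the dienone, all sensitive to basic fluoride, stay intact.

Compound list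
1 | pent-1-en-4-yne | C=CCC#C | starting material
2 | (E)-dimethyl(2-methylpenta-1,4-dien-1-yl)alane | C=CC/C(C)=C/[Al](C)C | intermediate
3 | (E)-1-iodo-2-methylpenta-1,4-diene | C=CC/C(C)=C/I | intermediate
4 | but-2-yn-1-ol | CC#CCO | starting material
5 | sodium (Z)-alkenylaluminate, five-membered C–Al–O chelate with two 2-methoxyethoxy ligands | CC1=CCO[Al-]1(OCCOC)OCCOC.[Na+] | intermediate
6 | (Z)-3-iodobut-2-en-1-ol | OC/C=C(/C)I | intermediate
7 | (Z)-triethyl[(3-iodobut-2-en-1-yl)oxy]silane | CC[Si](CC)(CC)OC/C=C(/C)I | intermediate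
8 | (S)-but-3-ene-1,2-diol | C=C[C@H](O)CO | starting material
9 | (S)-3,4-bis(triethylsilyloxy)but-1-ene | C=C[C@H](O[Si](CC)(CC)CC)CO[Si](CC)(CC)CC | intermediate
10 | (S)-2-(triethylsilyloxy)but-3-enal | C=C[C@H](O[Si](CC)(CC)CC)C=O | intermediate
11 | (E)-[4-(triethylsilyloxy)but-2-en-2-yl]lithium | CC[Si](CC)(CC)OC/C=C(/C)[Li] | intermediate
12 | (2Z,4R,5S)-3-methyl-1,5-bis(triethylsilyloxy)hepta-2,6-dien-4-ol | C=C[C@H](O[Si](CC)(CC)CC)[C@H](O)/C(C)=C\CO[Si](CC)(CC)CC | intermediate
13 | (2Z,4R,5S)-4-(tert-butyldimethylsilyloxy)-3-methyl-1,5-bis(triethylsilyloxy)hepta-2,6-diene | C=C[C@H](O[Si](CC)(CC)CC)[C@H](O[Si](C)(C)C(C)(C)C)/C(C)=C\CO[Si](CC)(CC)CC | intermediate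
14 | (2Z,4R,5S)-4-(tert-butyldimethylsilyloxy)-3-methyl-5-(triethylsilyloxy)hepta-2,6-dienal | C=C[C@H](O[Si](CC)(CC)CC)[C@H](O[Si](C)(C)C(C)(C)C)/C(C)=C\C=O | intermediate
15 | (E)-(2-methylpenta-1,4-dien-1-yl)lithium | C=CC/C(C)=C/[Li] | intermediate
16 | (4E,7Z,9R,10S)-9-(tert-butyldimethylsilyloxy)-4,8-dimethyl-10-(triethylsilyloxy)dodeca-1,4,7,11-tetraen-6-ol, both carbinol epimers | C=C[C@H](O[Si](CC)(CC)CC)[C@H](O[Si](C)(C)C(C)(C)C)/C(C)=C\C(O)/C=C(\C)CC=C | intermediate
17 | (4E,7Z,9R,10S)-9-(tert-butyldimethylsilyloxy)-4,8-dimethyl-10-(triethylsilyloxy)dodeca-1,4,7,11-tetraen-6-one | C=C[C@H](O[Si](CC)(CC)CC)[C@H](O[Si](C)(C)C(C)(C)C)/C(C)=C\C(=O)/C=C(\C)CC=C | intermediate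
18 | (1(10)E,3Z,7Z,5R,6S)-5-(tert-butyldimethylsilyloxy)-6-(triethylsilyloxy)-11,12,13-trinorgermacra-1(10),3,7-trien-2-one | CC[Si](CC)(CC)O[C@H]1/C=C\C/C(C)=C/C(=O)/C=C(/C)[C@H]1O[Si](C)(C)C(C)(C)C | intermediate
19 | (1(10)E,3Z,7Z,5R,6S)-5-(tert-butyldimethylsilyloxy)-6-hydroxy-11,12,13-trinorgermacra-1(10),3,7-trien-2-one | O[C@H]1/C=C\C/C(C)=C/C(=O)/C=C(/C)[C@H]1O[Si](C)(C)C(C)(C)C | intermediate
20 | (1(10)E,3Z,5R,6S,7R,8S)-5-(tert-butyldimethylsilyloxy)-7,8-epoxy-6-hydroxy-11,12,13-trinorgermacra-1(10),3-dien-2-one, cis epoxide syn to the C6 hydroxyl | O[C@H]2[C@H]1O[C@H]1C/C(C)=C/C(=O)/C=C(/C)[C@H]2O[Si](C)(C)C(C)(C)C | intermediate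
21 | diethylphosphonoacetic acid | CCOP(=O)(OCC)CC(=O)O | starting material
22 | (1(10)E,3Z,5R,6S,7S,8S)-5-(tert-butyldimethylsilyloxy)-6-[2-(diethoxyphosphoryl)acetoxy]-7,8-epoxy-11,12,13-trinorgermacra-1(10),3-dien-2-one | CCOP(=O)(OCC)CC(=O)O[C@H]2[C@H]1O[C@H]1C/C(C)=C/C(=O)/C=C(/C)[C@H]2O[Si](C)(C)C(C)(C)C | intermediate
23 | formaldehyde | C=O | starting material
24 | sodium enolate of 22 | CCOP(=O)(OCC)[CH-]C(=O)O[C@H]2[C@H]1O[C@H]1C/C(C)=C/C(=O)/C=C(/C)[C@H]2O[Si](C)(C)C(C)(C)C.[Na+] | intermediate
25 | sodium salt of the 11-(diethoxyphosphoryl)-8-hydroxy 12,6-lactone | CCOP(=O)(OCC)[C-]1C(=O)O[C@H]2[C@H]1[C@@H](O)C/C(C)=C/C(=O)/C=C(/C)[C@H]2O[Si](C)(C)C(C)(C)C.[Na+] | intermediate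
26 | (1(10)E,3Z,5R,6S,7R,8S)-5-(tert-butyldimethylsilyloxy)-8-hydroxy-2-oxogermacra-1(10),3,11(13)-trien-12,6-olide | C=C1C(=O)O[C@H]2[C@H]1[C@@H](O)C/C(C)=C/C(=O)/C=C(/C)[C@H]2O[Si](C)(C)C(C)(C)C | intermediate
27 | angelic acid, (Z)-2-methylbut-2-enoic acid | C/C=C(/C)C(=O)O | starting material
28 | angelic 2,4,6-trichlorobenzoic anhydride | C/C=C(/C)C(=O)OC(=O)c1c(Cl)cc(Cl)cc1Cl | intermediate
29 | (1(10)E,3Z,5R,6S,7R,8S)-8-angeloyloxy-5-(tert-butyldimethylsilyloxy)-2-oxogermacra-1(10),3,11(13)-trien-12,6-olide | C=C1C(=O)O[C@H]2[C@H]1[C@@H](OC(=O)/C(C)=C\C)C/C(C)=C/C(=O)/C=C(/C)[C@H]2O[Si](C)(C)C(C)(C)C | intermediate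
30 | (1(10)E,3Z,5R,6S,7R,8S)-8-angeloyloxy-5-hydroxy-2-oxogermacra-1(10),3,11(13)-trien-12,6-olide | C=C1C(=O)O[C@H]2[C@H]1[C@@H](OC(=O)/C(C)=C\C)C/C(C)=C/C(=O)/C=C(/C)[C@H]2O | target

Total step count: 17.
Longest linear sequence: 14 steps (from but-2-yn-1-ol through steps 2, 3 and 6 to 17).

Steps most likely to fail

Step 15. The weakly nucleophilic phosphonate carbanion may open the epoxide too slowly. Carbon‑to‑oxygen phosphoryl transfer to the C8 alkoxide with cyclopropane closure, or lactone migration to O8, would then compete with the annulation. The fallback sets out from 20 and comes back at 26. Steglich esterification of 20 with monoallyl malonate (DCC, DMAP) gives the allyl malonate ester F1. NaH in THF then closes the lactone by the classical malonate version of the same 5‑exo opening at C7, which has no phosphoryl group to migrate, and gives the α‑(allyloxycarbonyl) lactone F2. Pd(PPh3)4 with morpholine removes the allyl group to give the α‑carboxy lactone F3. Decarboxylative Mannich methylenation (aqueous formaldehyde, Et2NH, then NaOAc/AcOH, warm) gives 26.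

Step 11. Intermolecular metathesis through the C8 terminus (oligomerisation) may outpace closure of the strained ring onto the hindered C7 vinyl group. The fallback sets out from 13 and 3 and comes back at 18. Z‑selective cross‑metathesis of 13 with 3, using the molybdenum monoaryloxide pyrrolide alkylidene Mo(N-1-adamantyl)(CHCMe2Ph)(NC4H4)(O-2,6-(2,4,6-iPr3C6H2)2C6H3), joins C7 to C8 and gives the Z‑C7=C8 alkenyl iodide F4. Swern oxidative desilylation as in step 8 gives the enal F5. An intramolecular Nozaki–Hiyama–Kishi coupling (CrCl2, NiCl2 (cat.), DMSO/THF, high dilution) joins the C1 iodide to the C2 aldehyde and closes the ring to the cyclic bis‑allylic alcohol F6. Dess–Martin oxidation gives 18.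

Step 13. Facial selectivity may be poor if the ring conformation offers the vanadate ester the olefin face anti to O6, and the allylic alcohol may be oxidised to the enone instead. The fallback sets out from 19 and comes back at 22. Mitsunobu inversion of 19 with 4‑nitrobenzoic acid (PPh3, DIAD) gives the 6‑epi 4‑nitrobenzoate F7. Methanolysis (K2CO3, MeOH, 0 °C) gives the 6‑epi alcohol F8. Peracid epoxidation (mCPBA, NaHCO3, CH2Cl2), which in medium‑ring (Z)‑allylic alcohols takes the peripheral face anti to the hydroxyl, gives the trans epoxy alcohol F9, whose epoxide has the configuration required in 20. A second Mitsunobu reaction, with acid 21 (PPh3, DIAD), inverts C6 and installs the phosphonoacetate to give 22.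

Further compounds
F1 | step 15 | 6-O-[3-(allyloxy)-3-oxopropanoyl] ester of 20 (allyl malonate ester) | C=CCOC(=O)CC(=O)O[C@H]2[C@H]1O[C@H]1C/C(C)=C/C(=O)/C=C(/C)[C@H]2O[Si](C)(C)C(C)(C)C
F2 | step 15 | 11-(allyloxycarbonyl)-5-(tert-butyldimethylsilyloxy)-8-hydroxy 12,6-lactone, C11 epimers | C=CCOC(=O)C1C(=O)O[C@H]2[C@H]1[C@@H](O)C/C(C)=C/C(=O)/C=C(/C)[C@H]2O[Si](C)(C)C(C)(C)C
F3 | step 15 | 11-carboxy-5-(tert-butyldimethylsilyloxy)-8-hydroxy 12,6-lactone, C11 epimers | OC(=O)C1C(=O)O[C@H]2[C@H]1[C@@H](O)C/C(C)=C/C(=O)/C=C(/C)[C@H]2O[Si](C)(C)C(C)(C)C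
F4 | step 11 | open-chain C1 alkenyl iodide with Z-C7=C8, 5-OTBS, 6-OTES and primary 2-OTES | I/C=C(\C)C/C=C\[C@H](O[Si](CC)(CC)CC)[C@H](O[Si](C)(C)C(C)(C)C)/C(C)=C\CO[Si](CC)(CC)CC
F5 | step 11 | open-chain C1 alkenyl iodide C2 Z-enal with Z-C7=C8, 5-OTBS and 6-OTES | I/C=C(\C)C/C=C\[C@H](O[Si](CC)(CC)CC)[C@H](O[Si](C)(C)C(C)(C)C)/C(C)=C\C=O
F6 | step 11 | (1(10)E,3Z,7Z,5R,6S)-5-(tert-butyldimethylsilyloxy)-6-(triethylsilyloxy)-11,12,13-trinorgermacra-1(10),3,7-trien-2-ol, both C2 epimers | CC[Si](CC)(CC)O[C@H]1/C=C\C/C(C)=C/C(O)/C=C(/C)[C@H]1O[Si](C)(C)C(C)(C)C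
F7 | step 13 | 6-epi 4-nitrobenzoate of 19 | O=C(O[C@@H]1/C=C\C/C(C)=C/C(=O)/C=C(/C)[C@H]1O[Si](C)(C)C(C)(C)C)c1ccc(cc1)[N+](=O)[O-]
F8 | step 13 | 6-epi-19 (6-epi allylic alcohol) | O[C@@H]1/C=C\C/C(C)=C/C(=O)/C=C(/C)[C@H]1O[Si](C)(C)C(C)(C)C
F9 | step 13 | 6-epi-20 (cis 7,8-epoxide anti to the C6 hydroxyl) | O[C@@H]2[C@H]1O[C@H]1C/C(C)=C/C(=O)/C=C(/C)[C@H]2O[Si](C)(C)C(C)(C)C
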